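**Retrosynthetic overview**
1. Target ⇐ zerovalent-palladium deallylation ⇐ fluoride step that unmasks the C7' oxygen and closes furofuran ring 2 (O–C7'/C9) on a primary mesylate ⇐ ring 1 (O–C7/C9') closed one step earlier the same way; both closures keep the benzylic C–O bonds, so C7 and C7' are retained.
2. The acyclic triol ⇐ reduction of a 3,4-trans γ-butyrolactone (temporary ring, formed first) ⇐ aldol union of a syringyl lactone enolate with an aldehyde already carrying the complete threo arylglycerol β-aryl ether; C7 is fixed by chelation-controlled ketone reduction.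
3. Syringyl lactone ⇐ proposed new nickel–bis(oxazoline)-catalysed direct syn-aldol of a succinate thioimide with O-allylsyringaldehyde (sets C7' and C8').
4. Ether aldehyde ⇐ Evans syn-aldol of an aryloxyacetyl oxazolidinone with O-allylvanillin (sets Cα and Cβ, threo), then reduction, silylation and Br → CHO.

**Assumption:** the SMILES is read as the threo (αS,βS) arylglycerol β-ether of the exo,exo cis-fused (7R,7'R,8S,8'S) furofuran. Labels: C7/C8/C9 (ring B half) and C7'/C8'/C9' (syringyl half) for the furofuran; Cα/Cβ/Cγ for the glycerol chain.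

**Abbreviations:** TBS = tert-butyldimethylsilyl; ArS = 4-(allyloxy)-3,5-dimethoxyphenyl; ArG = 4-{[(1S,2S)-1-[4-(allyloxy)-3-methoxyphenyl]-1,3-bis(TBS-oxy)propan-2-yl]oxy}-3-methoxyphenyl; tBu-box = 2,2'-(propane-2,2-diyl)bis(4-tert-butyl-4,5-dihydro-1,3-oxazole).

## Route

Step 1
Reactants: 1 vanillin
Product: 2 4-(allyloxy)-3-methoxybenzaldehyde
Conditions: allyl bromide, K2CO3, DMF, 60 °C
Reagents that add atoms: allyl bromide, C=CCBr
Why: Williamson O-allylation of the phenoxide; the allyl ether tolerates every later base, hydride and Lewis-acid step and is removed last under neutral conditions.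

Step 2
Reactants: 3 4-bromo-2-methoxyphenol; 4 bromoacetic acid
Product: 5 (4-bromo-2-methoxyphenoxy)acetic acid
Conditions: NaOH, H2O, reflux; then HCl aq
Reagents that add atoms: none
Why: Williamson ether synthesis (SN2 of the phenoxide on bromoacetate); the aryl bromide is a masked formyl group for ring B.

Step 3
Reactants: 5 (4-bromo-2-methoxyphenoxy)acetic acid; 6 (R)-4-benzyl-1,3-oxazolidin-2-one
Product: 8 (4R)-4-benzyl-3-[(4-bromo-2-methoxyphenoxy)acetyl]-1,3-oxazolidin-2-one, via mixed pivalic anhydride 7 (not isolated)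
Conditions: PivCl, Et3N, THF, −20 °C; then 6, LiCl, −20 °C → rt
Reagents that add atoms: none
Why: N-acylation of the oxazolidinone through the mixed anhydride (LiCl/Et3N activation), a standard auxiliary loading with no stereocentre at risk.

Step 4
Reactants: 8 (4R)-4-benzyl-3-[(4-bromo-2-methoxyphenoxy)acetyl]-1,3-oxazolidin-2-one; 2 4-(allyloxy)-3-methoxybenzaldehyde
Product: 10 (4R)-3-[(2R,3S)-3-[4-(allyloxy)-3-methoxyphenyl]-2-(4-bromo-2-methoxyphenoxy)-3-hydroxypropanoyl]-4-benzyl-1,3-oxazolidin-2-one, via Z-boron enolate 9 (not isolated)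
Conditions: Bu2BOTf, iPr2NEt, CH2Cl2, −78 → 0 °C; then 2, −78 → 0 °C; then pH 7 buffer, MeOH, H2O2, 0 °C
Reagents that add atoms: none
Why: Evans syn-aldol: the Z-boron enolate reacts through a Zimmerman–Traxler chair on the face left open by the (R)-benzyl group, giving the 2,3-syn adduct, which is the threo arrangement and sets Cα (S) and Cβ (S in the target) together.

Step 5
Reactants: 10 the syn-aldol imide
Product: 11 (1S,2S)-1-[4-(allyloxy)-3-methoxyphenyl]-2-(4-bromo-2-methoxyphenoxy)propane-1,3-diol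
Conditions: LiBH4, H2O (1 equiv), THF, 0 °C
Reagents that add atoms: none
Why: reductive cleavage of the N-acyl oxazolidinone to the primary alcohol (auxiliary recovered); the aryloxy-bearing centre is not epimerised under these mild hydride conditions.

Step 6
Reactants: 11 the threo 1,3-diol
Product: 12 (1S,2S)-1-[4-(allyloxy)-3-methoxyphenyl]-2-(4-bromo-2-methoxyphenoxy)-1,3-bis(TBS-oxy)propane
Conditions: TBSOTf, 2,6-lutidine, CH2Cl2, 0 °C
Reagents that add atoms: tert-butyldimethylsilyl trifluoromethanesulfonate, CC(C)(C)[Si](C)(C)OS(=O)(=O)C(F)(F)F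
Why: silyl ether formation at both hydroxyls; the benzylic Cα oxygen stays protected (and cannot be sulfonylated or ionised) until the fluoride step.

Step 7
Reactants: 12 the bis-TBS aryl bromide
Product: 14 4-{[(1S,2S)-1-[4-(allyloxy)-3-methoxyphenyl]-1,3-bis(TBS-oxy)propan-2-yl]oxy}-3-methoxybenzaldehyde, via aryllithium 13 (not isolated)
Conditions: n-BuLi, THF, −78 °C; then DMF, −78 → 0 °C; NH4Cl aq
Reagents that add atoms: N,N-dimethylformamide, CN(C)C=O
Why: bromine–lithium exchange followed by formylation with DMF (Bouveault-type); exchange at −78 °C is far faster than any attack on the allyl or silyl ethers.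

Step 8
Reactants: 15 syringaldehyde
Product: 16 4-(allyloxy)-3,5-dimethoxybenzaldehyde
Conditions: allyl bromide, K2CO3, DMF, 70 °C
Reagents that add atoms: allyl bromide, C=CCBr
Why: Williamson O-allylation of the hindered phenoxide.

Step 9
Reactants: 17 1,3-thiazolidine-2-thione; 18 methyl 4-chloro-4-oxobutanoate
Product: 19 methyl 4-oxo-4-(2-thioxo-1,3-thiazolidin-3-yl)butanoate
Conditions: Et3N, CH2Cl2, 0 °C → rt
Reagents that add atoms: none
Why: N-acylation of the thiazolidinethione by the acid chloride gives the S,O-chelating thioimide donor for soft enolisation.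

Step 10
Reactants: 19 methyl 4-oxo-4-(2-thioxo-1,3-thiazolidin-3-yl)butanoate; 16 4-(allyloxy)-3,5-dimethoxybenzaldehyde
Product: 20 methyl (3R)-3-[(R)-ArS(TBS-oxy)methyl]-4-oxo-4-(2-thioxo-1,3-thiazolidin-3-yl)butanoate
Conditions: [Ni(tBu-box)](OTf)2 (10 mol%, one enantiomer, of the hand that gives 20), TBSOTf, 2,6-lutidine, CH2Cl2/PhMe, −78 → −20 °C
Reagents that add atoms: tert-butyldimethylsilyl trifluoromethanesulfonate, CC(C)(C)[Si](C)(C)OS(=O)(=O)C(F)(F)F
Why: Proposed new method: a catalytic enantioselective direct syn-aldol of a succinate-derived N-acyl thiazolidinethione that releases the adduct as its TBS ether, in which the cationic divalent nickel–bis(oxazoline) complex binds the thioimide through S and O so that 2,6-lutidine can deprotonate it to a square-planar chelated Z-enolate, the tert-butyl group next to the enolate oxygen blocks one enolate face, the silyl-triflate-activated aldehyde adds to the open face through an open antiperiplanar transition state (syn adduct, C8' and C7' set together), and O-silylation of the nickel aldolate by TBSOTf turns the catalyst over; the closest known reaction type is the nickel–bis(oxazoline)/silyl triflate soft-enolisation syn-aldol of simple N-propionyl thiazolidinethiones, not yet shown for a donor with a pendant ester or with a bulky silyl triflate.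

Step 11
Reactants: 20 the O-TBS syn-aldol thioimide
Product: 22 (4S)-4-[(R)-ArS(TBS-oxy)methyl]dihydrofuran-2(3H)-one, via hydroxy ester 21 (not isolated)
Conditions: NaBH4, THF/EtOH, 0 °C; then PPTS (cat.), PhMe, 50 °C
Reagents that add atoms: none
Why: chemoselective hydride reduction of the activated thioimide to the primary alcohol (methyl ester untouched), then acid-catalysed lactonisation of the γ-hydroxy ester; no bond to C7' or C8' is broken, and the silyl ether prevents closure through the C7' oxygen.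

Step 12
Reactants: 22 the syringyl lactone; 14 the ether aldehyde
Product: 24 (3R,4S)-3-[ArG(hydroxy)methyl]-4-[(R)-ArS(TBS-oxy)methyl]dihydrofuran-2(3H)-one (both carbinol epimers), via lithium enolate 23 (not isolated)
Conditions: LiN(iPr)2, THF, −78 °C; then 14, −78 °C; AcOH
Reagents that add atoms: none
Why: lithium-enolate aldol addition in which the aldehyde enters anti to the bulky C4 substituent, giving the 3,4-trans lactone and setting C8; the new carbinol centre forms unselectively and is corrected in steps 13 and 14.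

Step 13
Reactants: 24 the aldol adducts
Product: 25 (3R,4S)-3-(ArG-carbonyl)-4-[(R)-ArS(TBS-oxy)methyl]dihydrofuran-2(3H)-one
Conditions: Dess–Martin periodinane, NaHCO3, CH2Cl2, 0 °C → rt
Reagents that add atoms: none
Why: Dess–Martin oxidation converges both carbinol epimers on one β-keto lactone; its acidic C3 centre rests in the 3,4-trans (thermodynamic) configuration.

Step 14
Reactants: 25 the β-keto lactone
Product: 26 (3R,4S)-3-[(R)-ArG(hydroxy)methyl]-4-[(R)-ArS(TBS-oxy)methyl]dihydrofuran-2(3H)-one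
Conditions: Zn(BH4)2, Et2O/THF, −20 °C
Reagents that add atoms: none
Why: chelation-controlled reduction: zinc bridges the ketone and lactone carbonyl oxygens and hydride attacks the ketone face anti to the C4 ring substituent, giving the syn β-hydroxy lactone and setting C7 (R).

Step 15
Reactants: 26 the syn hydroxy lactone
Product: 27 (2S,3S)-2-[(R)-ArG(hydroxy)methyl]-3-[(R)-ArS(TBS-oxy)methyl]butane-1,4-diol
Conditions: LiAlH4, THF, 0 °C
Reagents that add atoms: none
Why: hydride reduction of the lactone to the 1,4-diol; alkyl silyl ethers and allyl aryl ethers are inert and no stereocentre is touched.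

Step 16
Reactants: 27 the triol
Product: 29 [(2R,3S,4S)-2-ArG-4-[(R)-ArS(TBS-oxy)methyl]tetrahydrofuran-3-yl]methyl methanesulfonate, via bis-mesylate 28 (not isolated)
Conditions: MsCl (2.1 equiv), 2,4,6-collidine, CH2Cl2, −20 → 0 °C; then Et3N, 40 °C
Reagents that add atoms: methanesulfonyl chloride, CS(=O)(=O)Cl
Why: collidine-mediated sulfonylation selective for the two primary hydroxyls, then 5-exo-tet Williamson-type cycloetherification of the free benzylic C7 hydroxyl onto the C9' mesylate (the only five-membered option) closes ring 1 with retention at C7, placing ArG trans to the C9 arm.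

Step 17
Reactants: 29 the tetrahydrofuran mesylate
Product: 31 (1S,2S)-1-[4-(allyloxy)-3-methoxyphenyl]-2-{4-[(1R,3aS,4R,6aS)-4-ArS-tetrahydro-1H,3H-furo[3,4-c]furan-1-yl]-2-methoxyphenoxy}propane-1,3-diol, via hydroxy mesylate 30 (not isolated)
Conditions: Bu4NF (5 equiv), THF, 0 °C → rt
Reagents that add atoms: none
Why: fluoride desilylation unmasks the C7' alkoxide, which displaces the remaining primary mesylate (5-exo-tet, retention at C7') to close ring 2 as the cis-fused exo,exo furofuran, while the two side-chain silyl ethers are cleaved in the same flask.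

Step 18
Reactants: 31 the bis-allyl ether
Product: 32 (1S,2S)-1-(4-hydroxy-3-methoxyphenyl)-2-{4-[(1R,3aS,4R,6aS)-4-(4-hydroxy-3,5-dimethoxyphenyl)tetrahydro-1H,3H-furo[3,4-c]furan-1-yl]-2-methoxyphenoxy}propane-1,3-diol
Conditions: Pd(PPh3)4 (5 mol%), morpholine, THF, rt
Reagents that add atoms: none
Why: Tsuji–Trost deallylation: zerovalent palladium ionises the aryl allyl ethers to π-allyl complexes that morpholine captures; the neutral conditions leave the three benzylic ethers and the benzylic alcohol untouched.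

## Compound list

1 | vanillin (4-hydroxy-3-methoxybenzaldehyde) | COc1cc(C=O)ccc1O | starting material
2 | 4-(allyloxy)-3-methoxybenzaldehyde | C=CCOc1ccc(C=O)cc1OC | intermediate
3 | 4-bromo-2-methoxyphenol | COc1cc(Br)ccc1O | starting material
4 | bromoacetic acid | OC(=O)CBr | starting material
5 | (4-bromo-2-methoxyphenoxy)acetic acid | COc1cc(Br)ccc1OCC(=O)O | intermediate
6 | (R)-4-benzyl-1,3-oxazolidin-2-one | O=C1N[C@H](Cc2ccccc2)CO1 | starting material
7 | (4-bromo-2-methoxyphenoxy)acetic pivalic anhydride | COc1cc(Br)ccc1OCC(=O)OC(=O)C(C)(C)C | intermediate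
8 | (4R)-4-benzyl-3-[(4-bromo-2-methoxyphenoxy)acetyl]-1,3-oxazolidin-2-one | COc1cc(Br)ccc1OCC(=O)N1[C@H](Cc2ccccc2)COC1=O | intermediate
9 | Z-dibutylboron enolate of 8 | CCCCB(CCCC)O/C(=C\Oc1ccc(Br)cc1OC)N1[C@H](Cc2ccccc2)COC1=O | intermediate
10 | (4R)-3-[(2R,3S)-3-[4-(allyloxy)-3-methoxyphenyl]-2-(4-bromo-2-methoxyphenoxy)-3-hydroxypropanoyl]-4-benzyl-1,3-oxazolidin-2-one | C=CCOc1ccc(cc1OC)[C@H](O)[C@@H](Oc1ccc(Br)cc1OC)C(=O)N1[C@H](Cc2ccccc2)COC1=O | intermediate
11 | (1S,2S)-1-[4-(allyloxy)-3-methoxyphenyl]-2-(4-bromo-2-methoxyphenoxy)propane-1,3-diol | C=CCOc1ccc(cc1OC)[C@H](O)[C@H](CO)Oc1ccc(Br)cc1OC | intermediate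
12 | (1S,2S)-1-[4-(allyloxy)-3-methoxyphenyl]-2-(4-bromo-2-methoxyphenoxy)-1,3-bis(tert-butyldimethylsilyloxy)propane | C=CCOc1ccc(cc1OC)[C@H](O[Si](C)(C)C(C)(C)C)[C@H](CO[Si](C)(C)C(C)(C)C)Oc1ccc(Br)cc1OC | intermediate
13 | aryllithium from 12 (Li in place of Br) | C=CCOc1ccc(cc1OC)[C@H](O[Si](C)(C)C(C)(C)C)[C@H](CO[Si](C)(C)C(C)(C)C)Oc1ccc([Li])cc1OC | intermediate
14 | 4-{[(1S,2S)-1-[4-(allyloxy)-3-methoxyphenyl]-1,3-bis(tert-butyldimethylsilyloxy)propan-2-yl]oxy}-3-methoxybenzaldehyde | C=CCOc1ccc(cc1OC)[C@H](O[Si](C)(C)C(C)(C)C)[C@H](CO[Si](C)(C)C(C)(C)C)Oc1ccc(C=O)cc1OC | intermediate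
15 | syringaldehyde (4-hydroxy-3,5-dimethoxybenzaldehyde) | COc1cc(C=O)cc(OC)c1O | starting material
16 | 4-(allyloxy)-3,5-dimethoxybenzaldehyde | C=CCOc1c(OC)cc(C=O)cc1OC | intermediate
17 | 1,3-thiazolidine-2-thione | S=C1NCCS1 | starting material
18 | methyl 4-chloro-4-oxobutanoate | COC(=O)CCC(Cl)=O | starting material
19 | methyl 4-oxo-4-(2-thioxo-1,3-thiazolidin-3-yl)butanoate | COC(=O)CCC(=O)N1CCSC1=S | intermediate
20 | methyl (3R)-3-[(R)-[4-(allyloxy)-3,5-dimethoxyphenyl](tert-butyldimethylsilyloxy)methyl]-4-oxo-4-(2-thioxo-1,3-thiazolidin-3-yl)butanoate | O=C(N1CCSC1=S)[C@H](CC(=O)OC)[C@@H](O[Si](C)(C)C(C)(C)C)c1cc(OC)c(OCC=C)c(OC)c1 | intermediate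
21 | methyl (3S)-3-[(R)-[4-(allyloxy)-3,5-dimethoxyphenyl](tert-butyldimethylsilyloxy)methyl]-4-hydroxybutanoate | COC(=O)C[C@@H](CO)[C@@H](O[Si](C)(C)C(C)(C)C)c1cc(OC)c(OCC=C)c(OC)c1 | intermediate
22 | (4S)-4-[(R)-[4-(allyloxy)-3,5-dimethoxyphenyl](tert-butyldimethylsilyloxy)methyl]dihydrofuran-2(3H)-one | O=C1C[C@@H](CO1)[C@@H](O[Si](C)(C)C(C)(C)C)c1cc(OC)c(OCC=C)c(OC)c1 | intermediate
23 | lithium enolate of 22 | [Li]OC1=C[C@@H](CO1)[C@@H](O[Si](C)(C)C(C)(C)C)c1cc(OC)c(OCC=C)c(OC)c1 | intermediate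
24 | (3R,4S)-3-[ArG(hydroxy)methyl]-4-[(R)-ArS(TBS-oxy)methyl]dihydrofuran-2(3H)-one, both carbinol epimers | C=CCOc1ccc(cc1OC)[C@H](O[Si](C)(C)C(C)(C)C)[C@H](CO[Si](C)(C)C(C)(C)C)Oc1ccc(cc1OC)C(O)[C@@H]1C(=O)OC[C@H]1[C@@H](O[Si](C)(C)C(C)(C)C)c1cc(OC)c(OCC=C)c(OC)c1 | intermediate
25 | (3R,4S)-3-(ArG-carbonyl)-4-[(R)-ArS(TBS-oxy)methyl]dihydrofuran-2(3H)-one | C=CCOc1ccc(cc1OC)[C@H](O[Si](C)(C)C(C)(C)C)[C@H](CO[Si](C)(C)C(C)(C)C)Oc1ccc(cc1OC)C(=O)[C@@H]1C(=O)OC[C@H]1[C@@H](O[Si](C)(C)C(C)(C)C)c1cc(OC)c(OCC=C)c(OC)c1 | intermediate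
26 | (3R,4S)-3-[(R)-ArG(hydroxy)methyl]-4-[(R)-ArS(TBS-oxy)methyl]dihydrofuran-2(3H)-one | C=CCOc1ccc(cc1OC)[C@H](O[Si](C)(C)C(C)(C)C)[C@H](CO[Si](C)(C)C(C)(C)C)Oc1ccc(cc1OC)[C@H](O)[C@@H]1C(=O)OC[C@H]1[C@@H](O[Si](C)(C)C(C)(C)C)c1cc(OC)c(OCC=C)c(OC)c1 | intermediate
27 | (2S,3S)-2-[(R)-ArG(hydroxy)methyl]-3-[(R)-ArS(TBS-oxy)methyl]butane-1,4-diol | C=CCOc1ccc(cc1OC)[C@H](O[Si](C)(C)C(C)(C)C)[C@H](CO[Si](C)(C)C(C)(C)C)Oc1ccc(cc1OC)[C@H](O)[C@H](CO)[C@@H](CO)[C@@H](O[Si](C)(C)C(C)(C)C)c1cc(OC)c(OCC=C)c(OC)c1 | intermediate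
28 | 1,4-bis(methanesulfonate) of 27 | C=CCOc1ccc(cc1OC)[C@H](O[Si](C)(C)C(C)(C)C)[C@H](CO[Si](C)(C)C(C)(C)C)Oc1ccc(cc1OC)[C@H](O)[C@H](COS(C)(=O)=O)[C@@H](COS(C)(=O)=O)[C@@H](O[Si](C)(C)C(C)(C)C)c1cc(OC)c(OCC=C)c(OC)c1 | intermediate
29 | [(2R,3S,4S)-2-ArG-4-[(R)-ArS(TBS-oxy)methyl]tetrahydrofuran-3-yl]methyl methanesulfonate | C=CCOc1ccc(cc1OC)[C@H](O[Si](C)(C)C(C)(C)C)[C@H](CO[Si](C)(C)C(C)(C)C)Oc1ccc(cc1OC)[C@@H]1OC[C@H]([C@H]1COS(C)(=O)=O)[C@@H](O[Si](C)(C)C(C)(C)C)c1cc(OC)c(OCC=C)c(OC)c1 | intermediate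
30 | fully desilylated 29 (free C7', Cα and Cγ hydroxyls, C9 mesylate) | C=CCOc1ccc(cc1OC)[C@H](O)[C@H](CO)Oc1ccc(cc1OC)[C@@H]1OC[C@H]([C@H]1COS(C)(=O)=O)[C@@H](O)c1cc(OC)c(OCC=C)c(OC)c1 | intermediate
31 | (1S,2S)-1-[4-(allyloxy)-3-methoxyphenyl]-2-{4-[(1R,3aS,4R,6aS)-4-[4-(allyloxy)-3,5-dimethoxyphenyl]tetrahydro-1H,3H-furo[3,4-c]furan-1-yl]-2-methoxyphenoxy}propane-1,3-diol | C=CCOc1ccc(cc1OC)[C@H](O)[C@H](CO)Oc1ccc(cc1OC)[C@@H]1OC[C@@H]2[C@H]1CO[C@H]2c1cc(OC)c(OCC=C)c(OC)c1 | intermediate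
32 | (1S,2S)-1-(4-hydroxy-3-methoxyphenyl)-2-{4-[(1R,3aS,4R,6aS)-4-(4-hydroxy-3,5-dimethoxyphenyl)tetrahydro-1H,3H-furo[3,4-c]furan-1-yl]-2-methoxyphenoxy}propane-1,3-diol (CNP0255927.3) | COc1cc([C@H](O)[C@H](CO)Oc2ccc([C@@H]3OC[C@@H]4[C@H]3CO[C@H]4c3cc(OC)c(O)c(OC)c3)cc2OC)ccc1O | target

## Step count and risks

Total step count: 18. Longest linear sequence: 13 steps (3 → 5 → 8 → 10 → 11 → 12 → 14 → 24 → 25 → 26 → 27 → 29 → 31 → 32, i.e. steps 2–7 and 12–18).

**Step 10 (the proposed new nickel-catalysed syn-aldol).** The pendant ester may compete for nickel, the bulky silyl triflate may slow turnover or erode the syn preference, and the ligand enantiomer that delivers the required facial sense has to be fixed in a first screen. The fallback is known auxiliary chemistry; it sets out from 16 (using 6 and 18) and returns to the route at 22. Oxazolidinone 6 is N-acylated with 18 (n-BuLi, THF, −78 °C) to give (4R)-4-benzyl-3-(4-methoxy-4-oxobutanoyl)-1,3-oxazolidin-2-one F1. Its Z-boron enolate (Bu2BOTf, iPr2NEt, CH2Cl2, −78 → 0 °C) adds to 16 in an auxiliary-controlled syn-aldol, and the aldolate closes onto the methyl ester on work-up to give the trans lactone imide F2. LiBH4 (THF, 0 °C → rt) reduces imide and lactone to the triol F3. TBSOTf/2,6-lutidine gives the tris-TBS ether F4. HF·pyridine in THF/pyridine at 0 °C frees the two primary hydroxyls to give the diol F5. TEMPO/PhI(OAc)2 then oxidises the less hindered primary alcohol and the resulting lactol to lactone 22.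

**Step 12 (aldol union of two advanced fragments).** Retro-aldol, incomplete conversion with the hindered enolate, or proton transfer could limit the yield. The fallback replaces aldol plus oxidation by a Claisen-type C-acylation; it sets out from 14 and returns at 25. Pinnick oxidation of 14 (NaClO2, NaH2PO4, 2-methyl-2-butene, tBuOH/H2O) gives the benzoic acid F6. 1,1'-Carbonyldiimidazole in THF converts it to the acyl imidazole F7. Enolate 23, made from 22 with 2.2 equivalents of LiN(iPr)2, is then acylated by F7 at −78 °C to give keto lactone 25 directly.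

**Step 16 (selective bis-mesylation and closure of ring 1).** The benzylic hydroxyl may be sulfonylated as well, a monomesylate may close the 9,9'-ether, and the outcome depends on the syn selectivity of step 14. The fallback forms the other C–O bond of ring 1; it sets out from 27 and returns at 29. Camphorsulfonic acid (10 mol%, CH2Cl2, 4 Å sieves, 0 °C) ionises the p-alkoxybenzylic C7 hydroxyl and the C9' hydroxyl captures the cation trans to the neighbouring CH2OH arm (5-exo, the kinetically and thermodynamically preferred 2,3-trans ring). This gives the tetrahydrofuran alcohol F8 whatever the C7 configuration of the triol. MsCl/Et3N (CH2Cl2, 0 °C) then converts F8 into mesylate 29.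

## Further compounds

F1 | step 10 | (4R)-4-benzyl-3-(4-methoxy-4-oxobutanoyl)-1,3-oxazolidin-2-one | COC(=O)CCC(=O)N1[C@H](Cc2ccccc2)COC1=O
F2 | step 10 | (4R)-3-{[(2R,3R)-2-[4-(allyloxy)-3,5-dimethoxyphenyl]-5-oxotetrahydrofuran-3-yl]carbonyl}-4-benzyl-1,3-oxazolidin-2-one | O=C([C@@H]1CC(=O)O[C@H]1c1cc(OC)c(OCC=C)c(OC)c1)N1[C@H](Cc2ccccc2)COC1=O
F3 | step 10 | (2S)-2-[(R)-[4-(allyloxy)-3,5-dimethoxyphenyl](hydroxy)methyl]butane-1,4-diol | OCC[C@@H](CO)[C@@H](O)c1cc(OC)c(OCC=C)c(OC)c1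
F4 | step 10 | (2S)-2-[(R)-[4-(allyloxy)-3,5-dimethoxyphenyl](tert-butyldimethylsilyloxy)methyl]-1,4-bis(tert-butyldimethylsilyloxy)butane | CC(C)(C)[Si](C)(C)OCC[C@@H](CO[Si](C)(C)C(C)(C)C)[C@@H](O[Si](C)(C)C(C)(C)C)c1cc(OC)c(OCC=C)c(OC)c1
F5 | step 10 | (2S)-2-[(R)-[4-(allyloxy)-3,5-dimethoxyphenyl](tert-butyldimethylsilyloxy)methyl]butane-1,4-diol | OCC[C@@H](CO)[C@@H](O[Si](C)(C)C(C)(C)C)c1cc(OC)c(OCC=C)c(OC)c1
F6 | step 12 | 4-{[(1S,2S)-1-[4-(allyloxy)-3-methoxyphenyl]-1,3-bis(tert-butyldimethylsilyloxy)propan-2-yl]oxy}-3-methoxybenzoic acid | C=CCOc1ccc(cc1OC)[C@H](O[Si](C)(C)C(C)(C)C)[C@H](CO[Si](C)(C)C(C)(C)C)Oc1ccc(cc1OC)C(=O)O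
F7 | step 12 | (4-{[(1S,2S)-1-[4-(allyloxy)-3-methoxyphenyl]-1,3-bis(tert-butyldimethylsilyloxy)propan-2-yl]oxy}-3-methoxyphenyl)(1H-imidazol-1-yl)methanone | C=CCOc1ccc(cc1OC)[C@H](O[Si](C)(C)C(C)(C)C)[C@H](CO[Si](C)(C)C(C)(C)C)Oc1ccc(cc1OC)C(=O)n1ccnc1
F8 | step 16 | [(2R,3S,4S)-2-ArG-4-[(R)-ArS(TBS-oxy)methyl]tetrahydrofuran-3-yl]methanol | C=CCOc1ccc(cc1OC)[C@H](O[Si](C)(C)C(C)(C)C)[C@H](CO[Si](C)(C)C(C)(C)C)Oc1ccc(cc1OC)[C@@H]1OC[C@H]([C@H]1CO)[C@@H](O[Si](C)(C)C(C)(C)C)c1cc(OC)c(OCC=C)c(OC)c1
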